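**Retrosynthetic overview**
- Sequoiaflavone ⇒ its tetra-O-isopropyl ether. BCl3 removes isopropyl groups but not the single methyl ether, which arrives with the last building block.
- Ring C of flavone unit 1 (the 5-hydroxy-7-methoxy half) ⇒ key C–O disconnection at O1–C2: a biaryl aldehyde is joined through oxygen to 2',6'-dihydroxy-4'-methoxyacetophenone, followed by O-to-C aroyl shift and cyclodehydration.
- C3'–C8'' biaryl bond ⇒ Suzuki coupling of 8-iodo-tri-O-isopropylapigenin with (5-formyl-2-isopropoxyphenyl)boronic acid; the iodide ⇒ apigenin.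
- Ring order: rings A, C and B of flavone unit 2 are bought as apigenin; ring B of unit 1 comes with the boronic acid and ring A with the acetophenone; ring C of unit 1 is the only ring built, and it is formed last.

Assumption: the target has no stereocentre and its 3'–8'' biaryl axis is taken as freely rotating at room temperature, so the compound as drawn is the only stereochemical form to be made.

**Step 1**
Reactants: 1 apigenin
Product: 2 tri-O-isopropylapigenin (5,7-diisopropoxy-2-(4-isopropoxyphenyl)-4H-chromen-4-one)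
Conditions: 2-iodopropane (6 equiv), Cs2CO3 (5 equiv), DMF, 70 °C
Reagents that add atoms: 2-iodopropane (CC(C)I)
Why: Williamson ether synthesis in which excess secondary iodide and Cs2CO3 in hot DMF also alkylate the hydrogen-bonded 5-OH, which must be capped so that the next step goes to C8 and not C6.

**Step 2**
Reactants: 2 tri-O-isopropylapigenin
Product: 3 8-iodo-tri-O-isopropylapigenin (8-iodo-5,7-diisopropoxy-2-(4-isopropoxyphenyl)-4H-chromen-4-one)
Conditions: N-iodosuccinimide (1.1 equiv), CF3CO2H (0.2 equiv), MeCN, 0 °C to rt, dark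
Reagents that add atoms: N-iodosuccinimide (O=C1CCC(=O)N1I)
Why: Electrophilic aromatic iodination, for which 5,7-dialkoxyflavones react at C8 (ortho to the 7-alkoxy group and the ring oxygen, para to the 5-alkoxy group), while C6 is shielded between two isopropoxy groups and ring B is deactivated by the pyranone.

**Step 3**
Reactants: 3 8-iodo-tri-O-isopropylapigenin; 4 (5-formyl-2-isopropoxyphenyl)boronic acid
Product: 5 3-(tri-O-isopropylapigenin-8-yl)-4-isopropoxybenzaldehyde
Conditions: Pd(OAc)2 (5 mol%), SPhos (2-dicyclohexylphosphino-2',6'-dimethoxybiphenyl, 10 mol%), K3PO4 (3 equiv), toluene/H2O 10:1, 90 °C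
Reagents that add atoms: none
Why: Suzuki–Miyaura cross-coupling in which the bulky electron-rich biarylphosphine lets zerovalent palladium insert into the hindered C8–I bond and drives reductive elimination to the tri-ortho-substituted biaryl, while the aldehyde, the ethers and the pyranone tolerate aqueous K3PO4.

**Step 4**
Reactants: 5 3-(tri-O-isopropylapigenin-8-yl)-4-isopropoxybenzaldehyde; 6 2',6'-dihydroxy-4'-methoxyacetophenone (1.3 equiv)
Product: 9 tetra-O-isopropylsequoiaflavone (isopropyl ethers at O4'/O5''/O7''/O4'''), via aryl ester 7 (not isolated), via beta-diketone 8 (not isolated)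
Conditions: 1,4-dimethyl-1,2,4-triazolium iodide (10 mol%), DBU (1.5 equiv), 3,3',5,5'-tetra-tert-butyldiphenoquinone (1.1 equiv), THF, rt; then KOC(CH3)3 (7 equiv), 0 to 50 °C; then AcOH, H2SO4 (cat.), 60 °C
Reagents that add atoms: none
Why: Proposed new method: a carbene-catalysed oxidative Baker–Venkataraman annulation in which the triazolylidene adds to aldehyde 5, the Breslow intermediate is oxidised by the diphenoquinone to an acyl azolium that aroylates a phenoxide oxygen of 6 (the key C–O bond, the future O1–C2 of ring C), KOC(CH3)3 then drives the O-to-C aroyl shift through the cyclic hemiketal, and acid closes and dehydrates the beta-diketone to the 5-hydroxy-7-methoxy pyranone; the closest known reaction types are carbene-catalysed oxidative esterification of aldehydes with phenols and the Baker–Venkataraman flavone synthesis from aroyl chlorides, which have not been merged into a direct aldehyde-to-flavone annulation.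

**Step 5**
Reactants: 9 tetra-O-isopropylsequoiaflavone
Product: 10 sequoiaflavone
Conditions: BCl3 (1 M in CH2Cl2, 10 equiv), CH2Cl2, -78 °C to rt; then MeOH, 1 M HCl, 50 °C
Reagents that add atoms: none
Why: Lewis-acid ether cleavage in which BCl3 cleaves the four secondary (isopropyl) aryl ethers through an ion-pair pathway at or below room temperature but leaves a methyl aryl ether that is not peri to the carbonyl (the 7-OMe) and the pyranone rings intact.

**Compound list**
1 | apigenin (5,7-dihydroxy-2-(4-hydroxyphenyl)-4H-chromen-4-one) | O=c1cc(-c2ccc(O)cc2)oc2cc(O)cc(O)c12 | starting material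
2 | 5,7-diisopropoxy-2-(4-isopropoxyphenyl)-4H-chromen-4-one (tri-O-isopropylapigenin) | CC(C)Oc1ccc(cc1)-c1cc(=O)c2c(OC(C)C)cc(OC(C)C)cc2o1 | intermediate
3 | 8-iodo-5,7-diisopropoxy-2-(4-isopropoxyphenyl)-4H-chromen-4-one | CC(C)Oc1ccc(cc1)-c1cc(=O)c2c(OC(C)C)cc(OC(C)C)c(I)c2o1 | intermediate
4 | (5-formyl-2-isopropoxyphenyl)boronic acid | CC(C)Oc1ccc(C=O)cc1B(O)O | starting material
5 | 3-[5,7-diisopropoxy-2-(4-isopropoxyphenyl)-4-oxo-4H-chromen-8-yl]-4-isopropoxybenzaldehyde | CC(C)Oc1ccc(cc1)-c1cc(=O)c2c(OC(C)C)cc(OC(C)C)c(-c3cc(C=O)ccc3OC(C)C)c2o1 | intermediate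
6 | 1-(2,6-dihydroxy-4-methoxyphenyl)ethan-1-one (2',6'-dihydroxy-4'-methoxyacetophenone) | CC(=O)c1c(O)cc(OC)cc1O | starting material
7 | 2-acetyl-3-hydroxy-5-methoxyphenyl 3-[5,7-diisopropoxy-2-(4-isopropoxyphenyl)-4-oxo-4H-chromen-8-yl]-4-isopropoxybenzoate | CC(=O)c1c(O)cc(OC)cc1OC(=O)c2ccc(OC(C)C)c(c2)-c3c(OC(C)C)cc(OC(C)C)c4c(=O)cc(oc34)-c5ccc(OC(C)C)cc5 | intermediate
8 | 1-(2,6-dihydroxy-4-methoxyphenyl)-3-{3-[5,7-diisopropoxy-2-(4-isopropoxyphenyl)-4-oxo-4H-chromen-8-yl]-4-isopropoxyphenyl}propane-1,3-dione | COc1cc(O)c(C(=O)CC(=O)c2ccc(OC(C)C)c(c2)-c3c(OC(C)C)cc(OC(C)C)c4c(=O)cc(oc34)-c5ccc(OC(C)C)cc5)c(O)c1 | intermediate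
9 | 8-[5-(5-hydroxy-7-methoxy-4-oxo-4H-chromen-2-yl)-2-isopropoxyphenyl]-5,7-diisopropoxy-2-(4-isopropoxyphenyl)-4H-chromen-4-one (tetra-O-isopropylsequoiaflavone) | COc1cc(O)c2c(=O)cc(-c3ccc(OC(C)C)c(c3)-c4c(OC(C)C)cc(OC(C)C)c5c(=O)cc(oc45)-c6ccc(OC(C)C)cc6)oc2c1 | intermediate
10 | sequoiaflavone (7-O-methylamentoflavone) | COc1cc(O)c2c(=O)cc(-c3ccc(O)c(-c4c(O)cc(O)c5c(=O)cc(-c6ccc(O)cc6)oc45)c3)oc2c1 | target

**Totals**
Total step count: 5. Longest linear sequence: 5 steps (apigenin 1 to sequoiaflavone 10); compounds 4 and 6 are bought.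

**Three steps most likely to fail**

Step 4 (the proposed new annulation). The chelated phenoxide of 6 may accept the acyl azolium slowly, double aroylation may compete, or the acyl shift may stall in the one-pot mixture. The fallback uses known chemistry at the enone oxidation level instead of the acyl level. It sets out from 5 and 6: Claisen–Schmidt condensation (KOH, EtOH/H2O, rt) gives the (E)-chalcone F1, which stands in equilibrium with its ring-closed racemic flavanone F2. Without separation, I2 (cat.) in DMSO at 120 °C oxidises both to the flavone, and the route is rejoined at 9.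

Step 3 (hindered Suzuki coupling). The new bond is flanked by the ring oxygen and two isopropoxy groups, and boronic acid 4 can protodeboronate before it couples. The fallback reverses the roles of the partners. It sets out from 3: Miyaura borylation (B2pin2, PdCl2(dppf), KOAc, dioxane, 90 °C) gives the 8-pinacolboronate F3. Purchased 3-bromo-4-hydroxybenzaldehyde is alkylated (2-iodopropane, K2CO3, DMF) to 3-bromo-4-isopropoxybenzaldehyde F4. Suzuki coupling of F3 with the unhindered, stable bromide F4 (Pd(OAc)2, SPhos, K3PO4) comes back to the route at 5.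

Step 5 (global de-isopropylation next to a methyl ether). Four ethers must fall, one of them at the hindered O7'', the product binds boron strongly, and long exposure could start to cleave the methyl ether. The fallback changes the order, so that no methyl ether is present when the Lewis acid is used. It sets out from 5: BCl3 (CH2Cl2, 0 °C to rt) gives the tetrahydroxy aldehyde F5. Acid-mediated Claisen–Schmidt condensation with 6 (BF3·OEt2, dioxane, rt to 50 °C) gives the chalcone F6, which closes in the same medium to the racemic flavanone F7. Dehydrogenation with I2 in pyridine at 95 °C, the standard flavanone-to-flavone oxidation for free polyphenols, then returns to the route at 10.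

**Further compounds**
F1 | step 4 | (E)-1-(2,6-dihydroxy-4-methoxyphenyl)-3-{3-[5,7-diisopropoxy-2-(4-isopropoxyphenyl)-4-oxo-4H-chromen-8-yl]-4-isopropoxyphenyl}prop-2-en-1-one | COc1cc(O)c(C(=O)/C=C/c2ccc(OC(C)C)c(c2)-c3c(OC(C)C)cc(OC(C)C)c4c(=O)cc(oc34)-c5ccc(OC(C)C)cc5)c(O)c1
F2 | step 4 | racemic 2,3-dihydro derivative of 9 at flavone unit 1 (5-hydroxy-7-methoxyflavanone carrying the protected biaryl at C2) | COc1cc(O)c2C(=O)CC(Oc2c1)c3ccc(OC(C)C)c(c3)-c4c(OC(C)C)cc(OC(C)C)c5c(=O)cc(oc45)-c6ccc(OC(C)C)cc6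
F3 | step 3 | 5,7-diisopropoxy-2-(4-isopropoxyphenyl)-8-(4,4,5,5-tetramethyl-1,3,2-dioxaborolan-2-yl)-4H-chromen-4-one | CC(C)Oc1ccc(cc1)-c1cc(=O)c2c(OC(C)C)cc(OC(C)C)c(B3OC(C)(C)C(C)(C)O3)c2o1
F4 | step 3 | 3-bromo-4-isopropoxybenzaldehyde | CC(C)Oc1ccc(C=O)cc1Br
F5 | step 5 | 3-[5,7-dihydroxy-2-(4-hydroxyphenyl)-4-oxo-4H-chromen-8-yl]-4-hydroxybenzaldehyde | O=Cc1ccc(O)c(c1)-c2c(O)cc(O)c3c(=O)cc(oc23)-c4ccc(O)cc4
F6 | step 5 | (E)-1-(2,6-dihydroxy-4-methoxyphenyl)-3-{3-[5,7-dihydroxy-2-(4-hydroxyphenyl)-4-oxo-4H-chromen-8-yl]-4-hydroxyphenyl}prop-2-en-1-one | COc1cc(O)c(C(=O)/C=C/c2ccc(O)c(c2)-c3c(O)cc(O)c4c(=O)cc(oc34)-c5ccc(O)cc5)c(O)c1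
F7 | step 5 | racemic 2,3-dihydrosequoiaflavone (flavanone at flavone unit 1) | COc1cc(O)c2C(=O)CC(Oc2c1)c3ccc(O)c(c3)-c4c(O)cc(O)c5c(=O)cc(oc45)-c6ccc(O)cc6
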